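## Retrosynthetic overview

1. The SMILES is read as (1R,2R,4aR,8aS)-2,5,5,8a-tetramethyl-1-[(3E,7E)-4,8,12-trimethyltrideca-3,7,11-trien-1-yl]decahydronaphthalen-2-ol. This is a cis-fused decalin: 4a-H, 8a-CH3 and the C1 chain lie on one face, the 2-OH on the other. The tertiary carbinol is made last from the C2 ketone and a methyl nucleophile.
2. The C1–side-chain bond and the carbinol ring are made together. A cis-hydrindan-1-one undergoes a one-carbon ring expansion (1,2-shift of its quaternary carbon) to a regiodefined decalone enolate, which is alkylated in the same flask with homofarnesyl iodide.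
3. The cis-hydrindanone comes from an enantioselective radical conjugate addition to 2-methylcyclopent-2-enone (C–C(CH3)2 bond, first stereocentre), then an intramolecular enolate alkylation (gem-dimethyl ring, quaternary carbon, cis fusion).
4. Homofarnesyl iodide comes from two zirconium-catalysed alkyne carboaluminations (both E alkenes), joined by a Negishi coupling and finished with ethylene oxide.
5. Ring order: cyclopentanone ring (bought), then the gem-dimethylcyclohexane ring (step 7), then enlargement of the five-membered ring to the carbinol ring (step 8).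

Assumption: the trimethylsilyl group of compound 6 is a protecting group on 4-bromobut-1-yne (five non-hydrogen atoms) and is not counted.

## Route

Step 1
Reactants: 1 5-bromo-2-methylpent-2-ene; 2 lithium acetylide–ethylenediamine complex
Product: 3 6-methylhept-5-en-1-yne
Conditions: DMSO, 10 → 25 °C
Reagents that add atoms: none
Why: SN2 alkylation of the acetylide at the primary homoallylic bromide (acetylide alkylation); no stereocentre is formed.

Step 2
Reactants: 3 6-methylhept-5-en-1-yne
Product: 5 (1E)-1-iodo-2,6-dimethylhepta-1,5-diene, via alkenylalane 4 (not isolated)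
Conditions: Me3Al, Cp2ZrCl2 (20 mol%), CH2Cl2, 23 °C; then I2, THF, −30 → 0 °C
Reagents that add atoms: trimethylaluminium C[Al](C)C; iodine II
Why: Negishi zirconium-catalysed carboalumination adds CH3 and Al syn across the terminal alkyne with Al on the terminal carbon, and iodinolysis of the C–Al bond goes with retention, so the trisubstituted alkene is E.

Step 3
Reactants: 5 (1E)-1-iodo-2,6-dimethylhepta-1,5-diene; 6 (4-bromobut-1-yn-1-yl)trimethylsilane
Product: 9 (5E)-6,10-dimethylundeca-5,9-dien-1-yne, via alkylzinc bromide 7 (not isolated), via silyl enyne 8 (not isolated)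
Conditions: 6, Zn, I2 (5 mol%), DMA, 80 °C; then 5, Pd(PPh3)4 (3 mol%), THF, 25 °C; then K2CO3, MeOH, 25 °C
Reagents that add atoms: none
Why: Zinc insertion into the primary bromide and Negishi coupling with the alkenyl iodide keep the E geometry (sp3–sp2 cross-coupling), and methanolysis removes the alkynyl silyl group.

Step 4
Reactants: 9 (5E)-6,10-dimethylundeca-5,9-dien-1-yne; 10 ethylene oxide
Product: 13 (3E,7E)-4,8,12-trimethyltrideca-3,7,11-trien-1-ol, via alkenylalane 11 (not isolated), via lithium alanate 12 (not isolated)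
Conditions: Me3Al, Cp2ZrCl2 (20 mol%), CH2Cl2, 23 °C; evaporate; n-BuLi, THF–hexane, −78 °C; 10, −78 → 0 °C; H2O
Reagents that add atoms: trimethylaluminium C[Al](C)C
Why: A second syn carboalumination (Negishi) sets the second E alkene, and the alkenylalanate opens ethylene oxide with retention at the alkenyl carbon to give the homoallylic alcohol.

Step 5
Reactants: 13 (3E,7E)-4,8,12-trimethyltrideca-3,7,11-trien-1-ol
Product: 14 (3E,7E)-1-iodo-4,8,12-trimethyltrideca-3,7,11-triene
Conditions: I2, PPh3, imidazole, CH2Cl2, 0 °C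
Reagents that add atoms: iodine II
Why: Appel iodination of the primary alcohol (SN2 on the alkoxyphosphonium ion) leaves the three trisubstituted alkenes untouched.

Step 6
Reactants: 15 2-methylcyclopent-2-en-1-one; 1 5-bromo-2-methylpent-2-ene
Product: 16 (3S)-3-(5-bromo-2-methylpentan-2-yl)-2-methylcyclopentan-1-one (both C2 epimers)
Conditions: Fe(acac)3 (30 mol%), 9-amino-9-deoxy-epi-quinine (20 mol%), CF3CO2H (40 mol%), PhSiH3, EtOH, 0 → 25 °C
Reagents that add atoms: none
Why: Proposed new method: an iron hydride transfers a hydrogen atom to the trisubstituted alkene of 1 to give the tertiary 5-bromo-2-methylpent-2-yl radical, which adds (Giese addition) to the β-carbon of the chiral iminium ion formed reversibly from 15 and the cinchona primary amine; the iminium ion is far more electrophilic than free 15, so the catalyst-bound pathway should outrun the racemic background, the catalyst shields one face and sets C3 as S (the quinidine-derived pseudoenantiomer is used if the sense proves opposite), and reduction of the α-iminyl radical by divalent iron followed by hydrolysis releases 16 and returns trivalent iron; the closest known reactions are the racemic iron-hydride reductive olefin–enone coupling and the chiral primary-amine iminium trapping of photogenerated radicals by cyclic enones.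

Step 7
Reactants: 16 (3S)-3-(5-bromo-2-methylpentan-2-yl)-2-methylcyclopentan-1-one
Product: 17 (3aR,7aS)-4,4,7a-trimethyloctahydro-1H-inden-1-one
Conditions: t-BuOK, t-BuOH–THF, 25 °C
Reagents that add atoms: none
Why: Under equilibrating conditions the more substituted enolate (C2) is alkylated by the tethered primary bromide (6-exo-tet intramolecular enolate alkylation); the three-atom tether from C3 can reach C2 only on its own face, so the new ring is cis-fused and C7a is set S with the methyl syn to H-3a, both C2 epimers of 16 converging.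

Step 8
Reactants: 17 (3aR,7aS)-4,4,7a-trimethyloctahydro-1H-inden-1-one; 14 (3E,7E)-1-iodo-4,8,12-trimethyltrideca-3,7,11-triene
Product: 21 (1R,4aR,8aS)-5,5,8a-trimethyl-1-[(3E,7E)-4,8,12-trimethyltrideca-3,7,11-trien-1-yl]octahydronaphthalen-2(1H)-one, via dibromomethyl alkoxide 18 (not isolated), via lithium carbenoid 19 (not isolated), via lithium enolate 20 (not isolated)
Conditions: CH2Br2, lithium 2,2,6,6-tetramethylpiperidide, THF, −78 °C; t-BuLi (2 equiv), −78 → 0 °C; then 14, DMPU, −40 → 25 °C
Reagents that add atoms: dibromomethane BrCBr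
Why: One-carbon ring expansion through a β-oxido carbenoid (dibromomethyllithium homologation): the 1,2-shift of the more substituted, quaternary C7a with retention gives only the enolate on the inserted carbon, and because the enolate ring sits in the half-chair with the C8 methylene axial (the other half-chair pushes a C5 methyl under the ring), the iodide attacks C1 on the convex face anti to C8, placing the chain cis to the angular methyl (1R).

Step 9
Reactants: 21 (1R,4aR,8aS)-5,5,8a-trimethyl-1-[(3E,7E)-4,8,12-trimethyltrideca-3,7,11-trien-1-yl]octahydronaphthalen-2(1H)-one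
Product: 22 (1R,2R,4aR,8aS)-2,5,5,8a-tetramethyl-1-[(3E,7E)-4,8,12-trimethyltrideca-3,7,11-trien-1-yl]decahydronaphthalen-2-ol
Conditions: MeLi, CeCl3, THF, −78 °C; H2O
Reagents that add atoms: methyllithium [Li]C
Why: Organocerium 1,2-addition avoids enolisation and C1 epimerisation; the axial trajectory is blocked by the syn-axial C8 methylene, so methyl enters equatorially on the convex face and gives the axial 2-hydroxyl trans to the side chain (2R).

## Compound list

1 | 5-bromo-2-methylpent-2-ene | CC(C)=CCCBr | starting material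
2 | lithium acetylide–ethylenediamine complex | [Li]C#C.NCCN | starting material
3 | 6-methylhept-5-en-1-yne | C#CCCC=C(C)C | intermediate
4 | [(1E)-2,6-dimethylhepta-1,5-dien-1-yl]dimethylaluminium | C[Al](C)/C=C(\C)CCC=C(C)C | intermediate
5 | (1E)-1-iodo-2,6-dimethylhepta-1,5-diene | I/C=C(\C)CCC=C(C)C | intermediate
6 | (4-bromobut-1-yn-1-yl)trimethylsilane | C[Si](C)(C)C#CCCBr | starting material
7 | bromo[4-(trimethylsilyl)but-3-yn-1-yl]zinc | C[Si](C)(C)C#CCC[Zn]Br | intermediate
8 | [(5E)-6,10-dimethylundeca-5,9-dien-1-yn-1-yl]trimethylsilane | C[Si](C)(C)C#CCC/C=C(\C)CCC=C(C)C | intermediate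
9 | (5E)-6,10-dimethylundeca-5,9-dien-1-yne | C#CCC/C=C(\C)CCC=C(C)C | intermediate
10 | ethylene oxide | C1CO1 | starting material
11 | dimethyl[(1E,5E)-2,6,10-trimethylundeca-1,5,9-trien-1-yl]aluminium | C[Al](C)/C=C(\C)CC/C=C(\C)CCC=C(C)C | intermediate
12 | lithium butyldimethyl[(1E,5E)-2,6,10-trimethylundeca-1,5,9-trien-1-yl]aluminate | [Li+].CCCC[Al-](C)(C)/C=C(\C)CC/C=C(\C)CCC=C(C)C | intermediate
13 | (3E,7E)-4,8,12-trimethyltrideca-3,7,11-trien-1-ol | OCC/C=C(\C)CC/C=C(\C)CCC=C(C)C | intermediate
14 | (3E,7E)-1-iodo-4,8,12-trimethyltrideca-3,7,11-triene | ICC/C=C(\C)CC/C=C(\C)CCC=C(C)C | intermediate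
15 | 2-methylcyclopent-2-en-1-one | CC1=CCCC1=O | starting material
16 | (3S)-3-(5-bromo-2-methylpentan-2-yl)-2-methylcyclopentan-1-one | CC1C(=O)CC[C@@H]1C(C)(C)CCCBr | intermediate
17 | (3aR,7aS)-4,4,7a-trimethyloctahydro-1H-inden-1-one | O=C1[C@@]2(C)CCCC(C)(C)[C@H]2CC1 | intermediate
18 | lithium (3aR,7aS)-1-(dibromomethyl)-4,4,7a-trimethyloctahydro-1H-inden-1-olate | [Li+].[O-]C1(C(Br)Br)[C@@]2(C)CCCC(C)(C)[C@H]2CC1 | intermediate
19 | lithium (3aR,7aS)-1-[bromo(lithio)methyl]-4,4,7a-trimethyloctahydro-1H-inden-1-olate | [Li+].[O-]C1(C([Li])Br)[C@@]2(C)CCCC(C)(C)[C@H]2CC1 | intermediate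
20 | lithium (4aR,8aS)-5,5,8a-trimethyl-3,4,4a,5,6,7,8,8a-octahydronaphthalen-2-olate | [Li+].[O-]C1=C[C@@]2(C)CCCC(C)(C)[C@H]2CC1 | intermediate
21 | (1R,4aR,8aS)-5,5,8a-trimethyl-1-[(3E,7E)-4,8,12-trimethyltrideca-3,7,11-trien-1-yl]octahydronaphthalen-2(1H)-one | CC(C)=CCC/C(C)=C/CC/C(C)=C/CC[C@@H]1[C@@]2(C)CCCC(C)(C)[C@H]2CCC1=O | intermediate
22 | (1R,2R,4aR,8aS)-2,5,5,8a-tetramethyl-1-[(3E,7E)-4,8,12-trimethyltrideca-3,7,11-trien-1-yl]decahydronaphthalen-2-ol | CC(C)=CCC/C(C)=C/CC/C(C)=C/CC[C@@H]1[C@@]2(C)CCCC(C)(C)[C@H]2CC[C@@]1(C)O | target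

## Step count and risks

Total steps: 9. Longest linear sequence: 7 (steps 1, 2, 3, 4, 5, 8, 9).

**Step 6 (new enantioselective radical conjugate addition).** The amine may be reduced or alkylated under the silane conditions, and the racemic background addition to free 15 may erode the selectivity. The fallback uses known chemistry, sets out from 15 and 1 and returns at 17. The coupling is run without the amine under the established iron-hydride conditions (Fe(acac)3, PhSiH3, EtOH–ethylene glycol, 60 °C) to give racemic 3-(5-bromo-2-methylpentan-2-yl)-2-methylcyclopentan-1-one F1. This is cyclised with t-BuOK as in step 7 to racemic cis-4,4,7a-trimethyloctahydro-1H-inden-1-one F2. F2 is resolved by the Johnson sulfoximine method: lithiated (S)-N,S-dimethyl-S-phenylsulfoximine (THF, −78 °C) adds to give the separable β-hydroxysulfoximine from the (3aR,7aS) ketone F3 and the β-hydroxysulfoximine from the enantiomeric ketone F4. After chromatography, thermolysis of F3 (toluene, 110 °C) gives 17.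

**Step 8 (ring expansion with alkylation by an unactivated iodide).** The hindered enolate 20 may alkylate slowly, allowing proton transfer and polyalkylation, and some CH2 migration may compete with migration of the quaternary carbon. The fallback sets out from 17 and returns at 22, bypassing 21.
- Enolate 20, made as in step 8, is trapped at −78 °C with the far more reactive tert-butyl bromoacetate to give tert-butyl 2-[(1R,4aR,8aS)-5,5,8a-trimethyl-2-oxodecahydronaphthalen-1-yl]acetate F5.
- MeLi/CeCl3 at −78 °C adds to the ketone only, giving tert-butyl 2-[(1R,2R,4aR,8aS)-2-hydroxy-2,5,5,8a-tetramethyldecahydronaphthalen-1-yl]acetate F6.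
- LiAlH4 gives (1R,2R,4aR,8aS)-1-(2-hydroxyethyl)-2,5,5,8a-tetramethyldecahydronaphthalen-2-ol F7.
- I2/PPh3/imidazole converts only the primary hydroxyl, giving (1R,2R,4aR,8aS)-1-(2-iodoethyl)-2,5,5,8a-tetramethyldecahydronaphthalen-2-ol F8.
- Alkenylalane 11 is quenched with I2 instead of ethylene oxide to give (1E,5E)-1-iodo-2,6,10-trimethylundeca-1,5,9-triene F9.
- F8 is treated with t-BuLi (3 equiv, −78 °C), then ZnBr2, and coupled with F9 under Pd(PPh3)4 catalysis (Negishi coupling) to give 22.

**Step 9 (facial selectivity of the methyl addition).** The axial C1 chain partly shields the face that the methyl group must use, so the 2-epimer may form. The fallback sets out from 21 and returns at 22. It replaces the kinetic addition by a reversible one: dimethylsulfoxonium methylide (Me3S(O)I, NaH, DMSO, 25 °C; Corey–Chaykovsky reaction) closes the betaine that carries the new C–C bond equatorial. This gives (1R,2R,4aR,8aS)-5,5,8a-trimethyl-1-[(3E,7E)-4,8,12-trimethyltrideca-3,7,11-trien-1-yl]octahydro-1H-spiro[naphthalene-2,2'-oxirane] F10. LiEt3BH (THF, 0 °C) opens it at the CH2 carbon to give 22.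

Further compounds
F1 | step 6 | racemic 3-(5-bromo-2-methylpentan-2-yl)-2-methylcyclopentan-1-one | CC1C(=O)CC[C@@H]1C(C)(C)CCCBr.CC1C(=O)CC[C@H]1C(C)(C)CCCBr
F2 | step 6 | racemic cis-4,4,7a-trimethyloctahydro-1H-inden-1-one | O=C1[C@@]2(C)CCCC(C)(C)[C@H]2CC1.O=C1[C@]2(C)CCCC(C)(C)[C@@H]2CC1
F3 | step 6 | (3aR,7aS)-4,4,7a-trimethyl-1-{[(S)-N-methyl-S-phenylsulfonimidoyl]methyl}octahydro-1H-inden-1-ol | CN=[S@](=O)(CC1(O)[C@@]2(C)CCCC(C)(C)[C@H]2CC1)c1ccccc1
F4 | step 6 | (3aS,7aR)-4,4,7a-trimethyl-1-{[(S)-N-methyl-S-phenylsulfonimidoyl]methyl}octahydro-1H-inden-1-ol | CN=[S@](=O)(CC1(O)[C@]2(C)CCCC(C)(C)[C@@H]2CC1)c1ccccc1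
F5 | step 8 | tert-butyl 2-[(1R,4aR,8aS)-5,5,8a-trimethyl-2-oxodecahydronaphthalen-1-yl]acetate | CC(C)(C)OC(=O)C[C@@H]1[C@@]2(C)CCCC(C)(C)[C@H]2CCC1=O
F6 | step 8 | tert-butyl 2-[(1R,2R,4aR,8aS)-2-hydroxy-2,5,5,8a-tetramethyldecahydronaphthalen-1-yl]acetate | CC(C)(C)OC(=O)C[C@@H]1[C@@]2(C)CCCC(C)(C)[C@H]2CC[C@@]1(C)O
F7 | step 8 | (1R,2R,4aR,8aS)-1-(2-hydroxyethyl)-2,5,5,8a-tetramethyldecahydronaphthalen-2-ol | OCC[C@@H]1[C@@]2(C)CCCC(C)(C)[C@H]2CC[C@@]1(C)O
F8 | step 8 | (1R,2R,4aR,8aS)-1-(2-iodoethyl)-2,5,5,8a-tetramethyldecahydronaphthalen-2-ol | ICC[C@@H]1[C@@]2(C)CCCC(C)(C)[C@H]2CC[C@@]1(C)O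
F9 | step 8 | (1E,5E)-1-iodo-2,6,10-trimethylundeca-1,5,9-triene | I/C=C(\C)CC/C=C(\C)CCC=C(C)C
F10 | step 9 | (1R,2R,4aR,8aS)-5,5,8a-trimethyl-1-[(3E,7E)-4,8,12-trimethyltrideca-3,7,11-trien-1-yl]octahydro-1H-spiro[naphthalene-2,2'-oxirane] | CC(C)=CCC/C(C)=C/CC/C(C)=C/CC[C@@H]1[C@@]2(C)CCCC(C)(C)[C@H]2CC[C@]13CO3
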